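**Strategy.** The chain (C1 benzylic to C15) is cut between C1 and the vinylic carbon C2. One operation, Zr-catalysed syn-methylalumination of a terminal alkyne followed by Pd-catalysed benzylation of the alkenylalane, forms the C1–C2 bond, installs the C3 methyl group and fixes the 2E geometry. It exploits the trisubstituted C2=C3 alkene that flanks the arene ring (ring A). Its precursor is a C2–C15 enyne diol with a C2≡C3 terminal alkyne, the 6Z alkene and the dihydropyran ring B (C11 from (S)-linalool), C5 and C12 being carbinols. The partner is a silyl-protected benzylic chloride. A double oxidation and desilylation finish the synthesis.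

Key step: step 13

Assumption: (S)-(+)-linalool of high enantiomeric purity is bought, since it alone sets C11; locants C1–C15 run along the chain from the benzylic carbon to the ring CMe2 carbon.

**Step 1**
Reactants: 1 (S)-(+)-linalool
Product: 4 (2S)-2,6,6-trimethyl-2-vinyl-3,6-dihydro-2H-pyran, via phenylselanyl tetrahydropyran 2 (not isolated), via selenoxide 3 (not isolated)
Conditions: PhSeCl, K2CO3, CH2Cl2, −78 °C → rt; then 30% H2O2, pyridine, 0 °C → rt
Reagents that add atoms: none
Why: Selenoetherification: PhSe+ adds to the electron-rich trisubstituted alkene and the tertiary hydroxyl opens the seleniranium ion at the tertiary carbon C15 (Markovnikov 6-endo closure); selenoxide syn-elimination can then only take a hydrogen from C13 because C15 is quaternary, and C11 keeps the configuration of linalool since no bond to it is broken.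

**Step 2**
Reactants: 4 (2S)-2,6,6-trimethyl-2-vinyl-3,6-dihydro-2H-pyran
Product: 5 (2R)-2,6,6-trimethyl-2-vinyl-3,6-dihydro-2H-pyran-3-ol (mixture of C12 epimers)
Conditions: SeO2 (0.5 equiv), t-BuOOH, CH2Cl2, rt
Reagents that add atoms: selenium dioxide O=[Se]=O (the oxygen atom; re-oxidised by tert-butyl hydroperoxide CC(C)(C)OO)
Why: Riley-type allylic oxidation (ene reaction, then [2,3]-sigmatropic shift) returns the alkene to C13=C14 and puts OH on the carbon that lost hydrogen; C12 carries the only allylic hydrogens (C11 and C15 are quaternary, the vinyl group has none), and the new carbinol centre forms as an epimer mixture that is erased in step 14.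

**Step 3**
Reactants: 5 (2R)-2,6,6-trimethyl-2-vinyl-3,6-dihydro-2H-pyran-3-ol
Product: 6 triethyl{[(2R)-2,6,6-trimethyl-2-vinyl-3,6-dihydro-2H-pyran-3-yl]oxy}silane
Conditions: TESCl, imidazole, DMF, rt
Reagents that add atoms: chlorotriethylsilane CC[Si](Cl)(CC)CC
Why: Standard silylation; the TES ether masks the acidic OH during the organolithium step 5 and keeps an alkoxide from chelating boron.

**Step 4**
Reactants: 6 triethyl{[(2R)-2,6,6-trimethyl-2-vinyl-3,6-dihydro-2H-pyran-3-yl]oxy}silane
Product: 7 2-{2-[(2R)-2,6,6-trimethyl-3-(triethylsilyloxy)-3,6-dihydro-2H-pyran-2-yl]ethyl}-4,4,5,5-tetramethyl-1,3,2-dioxaborolane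
Conditions: HBpin, [Ir(cod)Cl]2 (1.5 mol %), dppm, CH2Cl2, rt
Reagents that add atoms: pinacolborane [H]B1OC(C)(C)C(C)(C)O1
Why: Iridium-catalysed anti-Markovnikov hydroboration is selective for the monosubstituted vinyl group; the ring alkene is cis-disubstituted and flanked by two quaternary carbons, so it should not react.

**Step 5**
Reactants: 7 the C9 pinacol boronate
Product: 9 2-{3-[(2R)-2,6,6-trimethyl-3-(triethylsilyloxy)-3,6-dihydro-2H-pyran-2-yl]propyl}-4,4,5,5-tetramethyl-1,3,2-dioxaborolane, via chloromethyl boronate complex 8 (not isolated)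
Conditions: BrCH2Cl, n-BuLi, THF, −78 °C → rt
Reagents that add atoms: bromochloromethane ClCBr
Why: Matteson homologation: LiCH2Cl made in situ adds to boron and the primary alkyl group migrates with loss of chloride, inserting C8 as a CH2 group.

**Step 6**
Reactants: 10 but-2-yn-1-ol
Product: 12 (Z)-3-iodobut-2-en-1-ol, via cyclic alkenylalanate 11 (not isolated)
Conditions: NaAlH2(OCH2CH2OMe)2, Et2O, 0 °C → rt; then I2, THF, −78 → 0 °C
Reagents that add atoms: iodine II
Why: Red-Al trans-hydroalumination of the propargylic alcohol through the cyclic alanate puts aluminium on C3 cis to the CH2O group, and iodinolysis with retention gives the (Z)-iodide, whose geometry later becomes the 6Z alkene.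

**Step 7**
Reactants: 12 (Z)-3-iodobut-2-en-1-ol
Product: 13 (Z)-3-iodobut-2-enal
Conditions: MnO2, CH2Cl2, rt, dark
Reagents that add atoms: none
Why: MnO2 oxidation of a primary allylic alcohol; neutral conditions in the dark should preserve the (Z) geometry and the C–I bond.

**Step 8**
Reactants: 13 (Z)-3-iodobut-2-enal
Product: 14 (Z)-6-iodo-1-(triisopropylsilyl)hept-5-en-1-yn-4-ol (racemic)
Conditions: Zn dust, 3-bromo-1-(triisopropylsilyl)prop-1-yne, THF, 0 °C → rt
Reagents that add atoms: 3-bromo-1-(triisopropylsilyl)prop-1-yne BrCC#C[Si](C(C)C)(C(C)C)C(C)C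
Why: Barbier propargylation: the zinc reagent adds 1,2 to the aldehyde (SE2') to give the homopropargylic alcohol; the carbinol centre (later C5) is racemic and is destroyed in step 14, and the bulky silyl group keeps the alkyne out of the coupling in step 9.

**Step 9**
Reactants: 9 the C8 pinacol boronate; 14 (Z)-6-iodo-1-(triisopropylsilyl)hept-5-en-1-yn-4-ol
Product: 16 (Z)-9-[(2R)-3-hydroxy-2,6,6-trimethyl-3,6-dihydro-2H-pyran-2-yl]-6-methylnon-5-en-1-yn-4-ol (diastereomer mixture), via bis-silyl coupling product 15 (not isolated)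
Conditions: Pd(OAc)2 (5 mol %), SPhos, K3PO4, THF/H2O, 60 °C; then TBAF, THF, rt
Reagents that add atoms: none
Why: sp3–sp2 Suzuki–Miyaura coupling of a primary alkyl boronate with a vinyl iodide proceeds with retention of the (Z) geometry and tolerates the free hydroxyl; fluoride then removes the alkynyl TIPS and the O-TES groups on the crude product.

**Step 10**
Reactants: 17 4-methoxy-3-methylphenol
Product: 18 triisopropyl(4-methoxy-3-methylphenoxy)silane
Conditions: TIPSCl, imidazole, DMF, rt
Reagents that add atoms: chlorotriisopropylsilane CC(C)[Si](Cl)(C(C)C)C(C)C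
Why: Silylation of the phenol; the bulky TIPS group should survive the organolithium, organoaluminium and oxidation steps and shields the positions next to it from metalation.

**Step 11**
Reactants: 18 triisopropyl(4-methoxy-3-methylphenoxy)silane
Product: 20 [2-methoxy-3-methyl-5-(triisopropylsilyloxy)phenyl]methanol, via aryllithium 19 (not isolated)
Conditions: n-BuLi, TMEDA, Et2O, 0 °C → rt; then (CH2O)n, −78 °C → rt
Reagents that add atoms: formaldehyde (as paraformaldehyde) C=O
Why: Directed ortho-metalation: the methoxy group directs lithiation to its only free ortho position (the other bears the methyl group), and the aryllithium is hydroxymethylated.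

**Step 12**
Reactants: 20 [2-methoxy-3-methyl-5-(triisopropylsilyloxy)phenyl]methanol
Product: 22 [3-(chloromethyl)-4-methoxy-5-methylphenoxy]triisopropylsilane, via benzylic mesylate 21 (not isolated)
Conditions: MsCl, 2,4,6-collidine, LiCl, DMF, 0 °C
Reagents that add atoms: lithium chloride [Li+].[Cl-]
Why: Mesylation and in situ SN2 displacement by chloride give the benzylic chloride under non-acidic conditions that leave the aryl silyl ether intact.

**Step 13**
Reactants: 16 the enyne diol; 22 [3-(chloromethyl)-4-methoxy-5-methylphenoxy]triisopropylsilane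
Product: 24 (2E,6Z)-10-[(2R)-3-hydroxy-2,6,6-trimethyl-3,6-dihydro-2H-pyran-2-yl]-1-[2-methoxy-3-methyl-5-(triisopropylsilyloxy)phenyl]-3,7-dimethyldeca-2,6-dien-5-ol (diastereomer mixture), via alkenylalane 23 (not isolated)
Conditions: Me3Al (5 equiv), Cp2ZrCl2 (0.3 equiv), H2O (1 equiv), CH2Cl2, −30 → 0 °C; volatiles removed; then 22, Pd(PPh3)4 (5 mol %), THF, rt
Reagents that add atoms: trimethylaluminium C[Al](C)C (the C3 methyl group)
Why: Cp2ZrCl2-catalysed syn-methylalumination of the terminal alkyne (Negishi carboalumination) places the methyl group on C3 and aluminium on C2 on the same face to give 23; zerovalent palladium then inserts into the benzylic C–Cl bond of 22, the alkenyl group passes from aluminium to palladium with retention, and reductive elimination forms the C1–C2 bond. The closest known reaction type is the tandem alkyne carboalumination/cross-coupling of alkenylalanes with benzylic chlorides used to attach prenyl-type chains to arenes. No ring is closed and no stereocentre is formed; the 2E geometry is controlled by the syn addition and the stereoretentive transmetalation. The step needs regioselectivity (aluminium on the terminal carbon, secured by the terminal alkyne), chemoselectivity for the alkyne over the C6=C7 and ring alkenes (internal alkenes are not carboaluminated under these conditions) and tolerance of both carbinols, which excess Me3Al masks as aluminium alkoxides; the low-temperature, water-accelerated protocol limits Lewis-acid ionisation of the allylic C–O bonds and the chelation-driven loss of alkene geometry.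

**Step 14**
Reactants: 24 the coupled diol
Product: 25 (2E,6Z)-1-[2-methoxy-3-methyl-5-(triisopropylsilyloxy)phenyl]-3,7-dimethyl-10-[(2R)-2,6,6-trimethyl-3-oxo-3,6-dihydro-2H-pyran-2-yl]deca-2,6-dien-5-one
Conditions: Dess–Martin periodinane, NaHCO3, CH2Cl2, 0 °C → rt
Reagents that add atoms: none
Why: Dess–Martin oxidation converts both secondary allylic carbinols to ketones, so the diastereomers of 24 converge on one compound; the buffered, non-basic conditions should keep the C2=C3 alkene out of conjugation and the C6=C7 alkene Z.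

**Step 15**
Reactants: 25 the silyl-protected diketone
Product: 26 CNP0160516.2, (2E,6Z)-1-(5-hydroxy-2-methoxy-3-methylphenyl)-3,7-dimethyl-10-[(2R)-2,6,6-trimethyl-3-oxo-3,6-dihydro-2H-pyran-2-yl]deca-2,6-dien-5-one
Conditions: TBAF, AcOH, THF, 0 °C
Reagents that add atoms: none
Why: Fluoride cleaves the aryl silyl ether; buffering with AcOH keeps the medium non-basic so that the β,γ-unsaturated ketone, the (Z)-enone and the pyranone should survive.

**Compound list**
1 | (S)-(+)-linalool, (3S)-3,7-dimethylocta-1,6-dien-3-ol | C=C[C@@](C)(O)CCC=C(C)C | starting material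
2 | (6S)-2,2,6-trimethyl-3-(phenylselanyl)-6-vinyltetrahydro-2H-pyran (C3 epimers) | C=C[C@@]1(C)OC(C)(C)C([Se]c2ccccc2)CC1 | intermediate
3 | selenoxide of 2 | C=C[C@@]1(C)OC(C)(C)C([Se](=O)c2ccccc2)CC1 | intermediate
4 | (2S)-2,6,6-trimethyl-2-vinyl-3,6-dihydro-2H-pyran | C=C[C@@]1(C)OC(C)(C)C=CC1 | intermediate
5 | (2R)-2,6,6-trimethyl-2-vinyl-3,6-dihydro-2H-pyran-3-ol (C3 epimers) | C=C[C@@]1(C)OC(C)(C)C=CC1O | intermediate
6 | triethyl{[(2R)-2,6,6-trimethyl-2-vinyl-3,6-dihydro-2H-pyran-3-yl]oxy}silane | C=C[C@@]1(C)OC(C)(C)C=CC1O[Si](CC)(CC)CC | intermediate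
7 | 2-{2-[(2R)-2,6,6-trimethyl-3-(triethylsilyloxy)-3,6-dihydro-2H-pyran-2-yl]ethyl}-4,4,5,5-tetramethyl-1,3,2-dioxaborolane | CC1(C)OB(CC[C@@]2(C)OC(C)(C)C=CC2O[Si](CC)(CC)CC)OC1(C)C | intermediate
8 | lithium (chloromethyl)boronate complex of 7 | [Li+].CC1(C)O[B-](CCl)(CC[C@@]2(C)OC(C)(C)C=CC2O[Si](CC)(CC)CC)OC1(C)C | intermediate
9 | 2-{3-[(2R)-2,6,6-trimethyl-3-(triethylsilyloxy)-3,6-dihydro-2H-pyran-2-yl]propyl}-4,4,5,5-tetramethyl-1,3,2-dioxaborolane | CC1(C)OB(CCC[C@@]2(C)OC(C)(C)C=CC2O[Si](CC)(CC)CC)OC1(C)C | intermediate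
10 | but-2-yn-1-ol | CC#CCO | starting material
11 | sodium cyclic alkenylalanate (2,5-dihydro-1,2-oxaaluminole) | [Na+].CC1=CCO[Al-]1(OCCOC)OCCOC | intermediate
12 | (Z)-3-iodobut-2-en-1-ol | C/C(I)=C/CO | intermediate
13 | (Z)-3-iodobut-2-enal | C/C(I)=C/C=O | intermediate
14 | (Z)-6-iodo-1-(triisopropylsilyl)hept-5-en-1-yn-4-ol (racemic) | C/C(I)=C/C(O)CC#C[Si](C(C)C)(C(C)C)C(C)C | intermediate
15 | bis-silyl coupling product (alkynyl TIPS, O-TES) | CC(C)[Si](C#CCC(O)/C=C(/C)CCC[C@@]1(C)OC(C)(C)C=CC1O[Si](CC)(CC)CC)(C(C)C)C(C)C | intermediate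
16 | (Z)-9-[(2R)-3-hydroxy-2,6,6-trimethyl-3,6-dihydro-2H-pyran-2-yl]-6-methylnon-5-en-1-yn-4-ol | C#CCC(O)/C=C(/C)CCC[C@@]1(C)OC(C)(C)C=CC1O | intermediate
17 | 4-methoxy-3-methylphenol | COc1ccc(O)cc1C | starting material
18 | triisopropyl(4-methoxy-3-methylphenoxy)silane | COc1ccc(O[Si](C(C)C)(C(C)C)C(C)C)cc1C | intermediate
19 | [2-methoxy-3-methyl-5-(triisopropylsilyloxy)phenyl]lithium | COc1c([Li])cc(O[Si](C(C)C)(C(C)C)C(C)C)cc1C | intermediate
20 | [2-methoxy-3-methyl-5-(triisopropylsilyloxy)phenyl]methanol | COc1c(CO)cc(O[Si](C(C)C)(C(C)C)C(C)C)cc1C | intermediate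
21 | 2-methoxy-3-methyl-5-(triisopropylsilyloxy)benzyl methanesulfonate | COc1c(COS(C)(=O)=O)cc(O[Si](C(C)C)(C(C)C)C(C)C)cc1C | intermediate
22 | [3-(chloromethyl)-4-methoxy-5-methylphenoxy]triisopropylsilane | COc1c(CCl)cc(O[Si](C(C)C)(C(C)C)C(C)C)cc1C | intermediate
23 | (E)-alkenyl(dimethyl)alane with both carbinols as dimethylaluminium alkoxides | C[Al](C)/C=C(\C)CC(O[Al](C)C)/C=C(/C)CCC[C@@]1(C)OC(C)(C)C=CC1O[Al](C)C | intermediate
24 | (2E,6Z)-10-[(2R)-3-hydroxy-2,6,6-trimethyl-3,6-dihydro-2H-pyran-2-yl]-1-[2-methoxy-3-methyl-5-(triisopropylsilyloxy)phenyl]-3,7-dimethyldeca-2,6-dien-5-ol | COc1c(C)cc(O[Si](C(C)C)(C(C)C)C(C)C)cc1C/C=C(\C)CC(O)/C=C(/C)CCC[C@@]1(C)OC(C)(C)C=CC1O | intermediate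
25 | (2E,6Z)-1-[2-methoxy-3-methyl-5-(triisopropylsilyloxy)phenyl]-3,7-dimethyl-10-[(2R)-2,6,6-trimethyl-3-oxo-3,6-dihydro-2H-pyran-2-yl]deca-2,6-dien-5-one | COc1c(C)cc(O[Si](C(C)C)(C(C)C)C(C)C)cc1C/C=C(\C)CC(=O)/C=C(/C)CCC[C@@]1(C)OC(C)(C)C=CC1=O | intermediate
26 | CNP0160516.2 | COc1c(C)cc(O)cc1C/C=C(\C)CC(=O)/C=C(/C)CCC[C@@]1(C)OC(C)(C)C=CC1=O | target

**Step count.** Total: 15 steps. Longest linear sequence: 9 steps (steps 1–5, 9, 13, 14, 15, from (S)-linalool).

**Steps most likely to fail**

Step 13. The Lewis-acidic aluminium and zirconium species may ionise the allylic C–O bonds (the C5 aluminium alkoxide, the ring C15–O bond), or the alkoxide-laden alkenylalane may transfer its alkenyl group to palladium too slowly and be lost by protodealumination. The fallback avoids aluminium and sets out from 16. Silylation of both carbinols (TBSOTf, 2,6-lutidine) gives the bis-TBS ether F1. Copper-catalysed syn-borylmethylation of the alkyne (B2pin2, MeI, CuCl, Xantphos, NaOt-Bu, THF) gives the (E)-alkenyl pinacol boronate F2. Suzuki–Miyaura coupling of F2 with 22 (PdCl2(dppf), K3PO4, THF/H2O) forms the same C1–C2 bond and gives the coupled bis-TBS ether F3. HF·pyridine in THF/pyridine cleaves the two alkyl TBS ethers, leaves the aryl TIPS ether, and comes back to the route at 24.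

Step 2. The ene step at the hindered ring alkene may be sluggish, so that over-oxidation or oxygen delivery with allylic transposition competes. The fallback sets out from 4 and fixes the regiochemistry by mechanism. Schenck ene photooxygenation (O2, tetraphenylporphyrin, light, CH2Cl2) can only abstract hydrogen from C12 and gives the C14 hydroperoxide F4 with the alkene shifted to C12=C13. Ac2O/pyridine dehydrates it to the transposed enone F5. H2O2/NaOH gives the epoxy ketone F6. Wharton transposition (N2H4·H2O, AcOH, MeOH) moves the oxygen to C12 and the alkene to C13=C14, and comes back to the route at 5.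

Step 9. Transmetalation of the primary alkyl pinacol boronate may be slow, so that protodeboronation and decomposition or isomerisation of the (Z)-vinyl iodide take over. The fallback sets out from 9. Oxidation (NaBO3·4H2O, THF/H2O) gives the primary alcohol F7, and Appel iodination (I2, PPh3, imidazole) gives the primary iodide F8. Zinc insertion (Zn dust, LiCl, THF) gives the alkylzinc iodide F9. Negishi coupling of F9 (in excess, to allow for the free hydroxyl) with 14 under PdCl2(dppf) in THF gives 15, and the TBAF treatment of step 9 then comes back to the route at 16.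

**Further compounds**
F1 | step 13 | bis-TBS ether of 16 | C#CCC(O[Si](C)(C)C(C)(C)C)/C=C(/C)CCC[C@@]1(C)OC(C)(C)C=CC1O[Si](C)(C)C(C)(C)C
F2 | step 13 | (E)-alkenyl pinacol boronate from F1 | CC1(C)OB(/C=C(\C)CC(O[Si](C)(C)C(C)(C)C)/C=C(/C)CCC[C@@]2(C)OC(C)(C)C=CC2O[Si](C)(C)C(C)(C)C)OC1(C)C
F3 | step 13 | bis-TBS ether of 24 | COc1c(C)cc(O[Si](C(C)C)(C(C)C)C(C)C)cc1C/C=C(\C)CC(O[Si](C)(C)C(C)(C)C)/C=C(/C)CCC[C@@]1(C)OC(C)(C)C=CC1O[Si](C)(C)C(C)(C)C
F4 | step 2 | 3-hydroperoxy-2,2,6-trimethyl-6-vinyl-3,6-dihydro-2H-pyran (C14 hydroperoxide) | C=C[C@@]1(C)OC(C)(C)C(OO)C=C1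
F5 | step 2 | 2,2,6-trimethyl-6-vinyl-2H-pyran-3(6H)-one (transposed enone) | C=C[C@@]1(C)OC(C)(C)C(=O)C=C1
F6 | step 2 | 4,5-epoxy-2,2,6-trimethyl-6-vinyltetrahydro-2H-pyran-3-one | C=C[C@@]1(C)OC(C)(C)C(=O)C2OC12
F7 | step 9 | 3-[(2R)-2,6,6-trimethyl-3-(triethylsilyloxy)-3,6-dihydro-2H-pyran-2-yl]propan-1-ol | OCCC[C@@]1(C)OC(C)(C)C=CC1O[Si](CC)(CC)CC
F8 | step 9 | triethyl{[(2R)-2-(3-iodopropyl)-2,6,6-trimethyl-3,6-dihydro-2H-pyran-3-yl]oxy}silane | ICCC[C@@]1(C)OC(C)(C)C=CC1O[Si](CC)(CC)CC
F9 | step 9 | alkylzinc iodide from F8 | I[Zn]CCC[C@@]1(C)OC(C)(C)C=CC1O[Si](CC)(CC)CC
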